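**Plan**

- Retrosynthesis: C7=C8 is cut first (Julia–Kocienski olefination) into a cyclopentylmethyl tetrazolyl sulfone and the C30 aldehyde apo-8'-lycopenal. The aldehyde is cut at C7'=C8' (Wittig) into a geranyl phosphonium salt and the C20 dialdehyde crocetindialdehyde.
- In the ring fragment the two C1–CH3 bonds lead back to a cis-fused γ-lactone, and its C6–H and C2–H bonds to a fused hydroxy butenolide. The butenolide is cut at C6–C7 (Stille coupling) and C2–C6 (Dieckmann-type acylation), which leaves an alkylated lactic acid acetal.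
- Forward: the cyclopentane ring closes first (step 5), the butenolide ring second (step 7), the ring-fusion alkene is then hydrogenated (step 8), the lactone is opened, and the separately built polyene chain is joined last (step 15).
- Feature that makes the key step possible (carotenoid numbering: ring C2–C6, C1 on C2, C7 on C6): the tertiary C5 hydroxyl is allylic to the C2=C6 ring-fusion alkene of the planar cyclopenta[c]furanone and lies on the ring face that must carry H-6 and H-2. One hydroxyl-bound syn addition of H2 therefore sets both centres.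
- Stereochemistry: C5 comes from (S)-lactic acid by enolate allylation of its pivalaldehyde acetal with retention; C6 and C2 follow from C5 in step 8; the E alkenes come from the Wittig and Julia–Kocienski reactions with thermal or iodine equilibration.

Key step: step 8

Remark: crocetindialdehyde and (tributylstannyl)methanol are taken as purchased reagents, and the descriptors 2R,5R,6R for the target are those read from the given structure (C5 hydroxyl cis to H-6 and H-2).

**Route**

Step 1
Reactants: 1 (S)-lactic acid
Product: 2 (2S,5S)-2-tert-butyl-5-methyl-1,3-dioxolan-4-one (cis acetal)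
Conditions: pivalaldehyde, TsOH·H2O (cat.), H2SO4 (cat.), pentane, reflux with water separator; crystallisation from pentane/ether at −78 °C
Reagents that add atoms: pivalaldehyde, CC(C)(C)C=O
Why: Acid-catalysed acetalisation (1,3-dioxolan-4-one formation) with azeotropic removal of water should favour the cis acetal, which crystallises, so the lactic acid stereocentre is kept and a second, acetal stereocentre is created that will later relay it.

Step 2
Reactants: 2 (2S,5S)-2-tert-butyl-5-methyl-1,3-dioxolan-4-one
Product: 4 (2S,5R)-2-tert-butyl-5-methyl-5-(prop-2-en-1-yl)-1,3-dioxolan-4-one, via lithium enolate 3 (not isolated)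
Conditions: LDA (LiN(iPr)2), THF, −78 °C; allyl bromide, −78 °C → −30 °C
Reagents that add atoms: allyl bromide, C=CCBr
Why: The enolate is planar at the former carbinol carbon, and alkylation should occur anti to the tert-butyl group of the acetal centre (self-regeneration of the stereocentre), so that allyl takes the place of the original hydrogen with retention and the quaternary carbinol carbon (later C5) is set; any minor epimer is a separable diastereomer.

Step 3
Reactants: 4 (2S,5R)-2-tert-butyl-5-methyl-5-(prop-2-en-1-yl)-1,3-dioxolan-4-one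
Product: 5 methyl (2E)-4-[(2S,4R)-2-tert-butyl-4-methyl-5-oxo-1,3-dioxolan-4-yl]but-2-enoate
Conditions: methyl acrylate (5 equiv), second-generation Hoveyda–Grubbs catalyst RuCl2(H2IMes)(=CH-C6H4-2-OiPr) (3 mol%), CH2Cl2, 40 °C
Reagents that add atoms: methyl acrylate, C=CC(=O)OC
Why: Olefin cross-metathesis of the terminal alkene with an excess of the electron-poor acrylate, driven by loss of ethylene, should give the chain-extended enoate, whose geometry is of no consequence because the alkene is reduced next.

Step 4
Reactants: 5 methyl (2E)-4-[(2S,4R)-2-tert-butyl-4-methyl-5-oxo-1,3-dioxolan-4-yl]but-2-enoate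
Product: 6 methyl 4-[(2S,4R)-2-tert-butyl-4-methyl-5-oxo-1,3-dioxolan-4-yl]butanoate
Conditions: H2 (1 atm), palladium on carbon (Pd/C, 10 wt%), EtOAc, rt
Reagents that add atoms: none
Why: Heterogeneous hydrogenation of the disubstituted enoate alkene leaves the acetal, the esters and the quaternary centre untouched.

Step 5
Reactants: 6 methyl 4-[(2S,4R)-2-tert-butyl-4-methyl-5-oxo-1,3-dioxolan-4-yl]butanoate
Product: 7 methyl (3R)-3-hydroxy-3-methyl-2-oxocyclopentane-1-carboxylate (keto/enol and C1 epimers)
Conditions: LiHMDS (LiN(SiMe3)2, 2.2 equiv), THF, −78 °C → 0 °C; aq. NH4Cl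
Reagents that add atoms: none
Why: Dieckmann-type condensation (intramolecular Claisen acylation, 5-exo-trig): the enolate of the only enolisable ester should attack the activated dioxolanone carbonyl, the tetrahedral intermediate expels the acetal oxygen, pivalaldehyde is lost to unveil the tertiary hydroxyl, and deprotonation of the β-keto ester by the second equivalent of base drives the closure; the quaternary centre cannot epimerise.

Step 6
Reactants: 7 methyl (3R)-3-hydroxy-3-methyl-2-oxocyclopentane-1-carboxylate
Product: 9 methyl (3R)-3-hydroxy-3-methyl-2-{[(trifluoromethyl)sulfonyl]oxy}cyclopent-1-ene-1-carboxylate, via sodium enolate 8 (not isolated)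
Conditions: NaH (1.05 equiv), THF, 0 °C; PhNTf2, 0 °C → rt
Reagents that add atoms: N-phenylbis(trifluoromethanesulfonimide), O=S(=O)(N(c1ccccc1)S(=O)(=O)C(F)(F)F)C(F)(F)F
Why: The β-keto ester C–H is by far the most acidic site, so one equivalent of NaH should give only the stabilised enolate, which PhNTf2 sulfonylates on oxygen (enol triflate formation) while leaving the hindered tertiary alcohol alone.

Step 7
Reactants: 9 methyl (3R)-3-hydroxy-3-methyl-2-{[(trifluoromethyl)sulfonyl]oxy}cyclopent-1-ene-1-carboxylate
Product: 11 (4R)-4-hydroxy-4-methyl-3,4,5,6-tetrahydro-1H-cyclopenta[c]furan-1-one, via hydroxymethyl ester 10 (not isolated)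
Conditions: Bu3SnCH2OH (1.3 equiv), Pd(PPh3)4 (5 mol%), LiCl (3 equiv), 1,4-dioxane, 100 °C
Reagents that add atoms: (tributylstannyl)methanol, OC[Sn](CCCC)(CCCC)CCCC
Why: Stille coupling of the electron-poor vinyl triflate (oxidative addition to zerovalent palladium, chloride-assisted transfer of the hydroxymethyl group, reductive elimination) should install C7 as a cis-γ-hydroxy enoate, which lactonises in the flask to the butenolide; the tertiary alcohol needs no protection.

Step 8
Reactants: 11 (4R)-4-hydroxy-4-methyl-3,4,5,6-tetrahydro-1H-cyclopenta[c]furan-1-one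
Product: 12 (3aS,4R,6aR)-4-hydroxy-4-methylhexahydro-1H-cyclopenta[c]furan-1-one (cis-fused; H-3a and H-6a cis to the hydroxyl)
Conditions: [Ir(cod)(PCy3)(py)]PF6 (10 mol%, two portions), H2 (1 atm), dry CH2Cl2, 0 °C → rt
Reagents that add atoms: none
Why: Hydrogen removes cyclooctadiene from the monovalent iridium cation and leaves a trivalent dihydride with free sites, which are taken by the tertiary C5 hydroxyl of 11 and, on the same face, by the C2=C6 ring-fusion alkene; migratory insertion and C–H reductive elimination then deliver both hydrogens to that face. The closest known reaction type is the hydroxyl-directed hydrogenation of cyclic allylic and homoallylic alcohols, tetrasubstituted alkenes included, with cationic iridium phosphine–pyridine catalysts. No ring is closed, since the bicycle is already in place. C6 (ring-fusion carbon 3a) and C2 (6a) are both controlled by the C5 carbinol centre: the metal is held on the hydroxyl face, and syn addition makes the ring fusion cis, so H-6, H-2 and the C5 oxygen end up on one face and C7, C1 and the C5 methyl on the other. The step needs facial selectivity and chemoselectivity for the alkene over the allylic C7–O bond of the lactone; the planar butenolide offers no competing bias beyond the smaller size of hydroxyl against methyl, which points the same way, and the homogeneous cationic catalyst in a non-coordinating solvent is not expected to cleave the lactone C–O bond.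

Step 9
Reactants: 12 (3aS,4R,6aR)-4-hydroxy-4-methylhexahydro-1H-cyclopenta[c]furan-1-one
Product: 13 (1R,2S,3R)-2-(hydroxymethyl)-3-(2-hydroxypropan-2-yl)-1-methylcyclopentan-1-ol
Conditions: MeLi (4 equiv), THF, −78 °C → 0 °C; aq. NH4Cl
Reagents that add atoms: methyllithium, [Li]C
Why: Double addition of MeLi to the lactone carbonyl through the methyl ketone should give the dimethyl carbinol at C1 and free the C7 alkoxide, one further equivalent being consumed by the C5 hydroxyl; fast addition at low temperature should outrun enolisation at C2, and no stereocentre is touched.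

Step 10
Reactants: 13 (1R,2S,3R)-2-(hydroxymethyl)-3-(2-hydroxypropan-2-yl)-1-methylcyclopentan-1-ol
Product: 14 (1R,2R,3R)-3-(2-hydroxypropan-2-yl)-1-methyl-2-{[(1-phenyl-1H-tetrazol-5-yl)sulfanyl]methyl}cyclopentan-1-ol
Conditions: 1-phenyl-1H-tetrazole-5-thiol (1.5 equiv), PPh3, DIAD, THF, 0 °C → rt
Reagents that add atoms: 1-phenyl-1H-tetrazole-5-thiol, Sc1nnnn1-c1ccccc1
Why: Mitsunobu thioetherification: only the primary C7 alcohol forms an alkoxyphosphonium ion, which the acidic, highly nucleophilic tetrazolethiolate displaces, the two tertiary alcohols being inert; an excess of thiol should keep ring closure by the C1 hydroxyl to a cyclic ether from competing.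

Step 11
Reactants: 14 (1R,2R,3R)-3-(2-hydroxypropan-2-yl)-1-methyl-2-{[(1-phenyl-1H-tetrazol-5-yl)sulfanyl]methyl}cyclopentan-1-ol
Product: 15 (1R,2R,3R)-3-(2-hydroxypropan-2-yl)-1-methyl-2-{[(1-phenyl-1H-tetrazol-5-yl)sulfonyl]methyl}cyclopentan-1-ol
Conditions: (NH4)6Mo7O24·4H2O (10 mol%), 30% aq. H2O2, EtOH, 0 °C → rt
Reagents that add atoms: hydrogen peroxide, OO
Why: Molybdate-catalysed oxidation with hydrogen peroxide should take the sulfide through the sulfoxide to the sulfone without touching the tertiary alcohols.

Step 12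
Reactants: 15 (1R,2R,3R)-3-(2-hydroxypropan-2-yl)-1-methyl-2-{[(1-phenyl-1H-tetrazol-5-yl)sulfonyl]methyl}cyclopentan-1-ol
Product: 16 5-[({(1R,2R,5R)-2-methyl-2-[(trimethylsilyl)oxy]-5-{2-[(trimethylsilyl)oxy]propan-2-yl}cyclopentyl}methyl)sulfonyl]-1-phenyl-1H-tetrazole
Conditions: 1-(trimethylsilyl)imidazole (3 equiv), CH2Cl2, rt
Reagents that add atoms: 1-(trimethylsilyl)imidazole, C[Si](C)(C)n1ccnc1
Why: Neutral silyl transfer from the N-silylimidazole should cap both hindered tertiary hydroxyls, so that no alkoxide can attack the tetrazole ring (Smiles-type ipso substitution) under the basic olefination conditions.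

Step 13
Reactants: 17 geranyl bromide [(2E)-1-bromo-3,7-dimethylocta-2,6-diene]
Product: 18 [(2E)-3,7-dimethylocta-2,6-dien-1-yl]triphenylphosphonium bromide
Conditions: PPh3, toluene, rt
Reagents that add atoms: triphenylphosphine, c1ccc(cc1)P(c1ccccc1)c1ccccc1
Why: SN2 quaternisation of triphenylphosphine by the primary allylic bromide should give the salt with the E-configured trisubstituted alkene unchanged.

Step 14
Reactants: 18 [(2E)-3,7-dimethylocta-2,6-dien-1-yl]triphenylphosphonium bromide; 19 crocetindialdehyde [(2E,4E,6E,8E,10E,12E,14E)-2,6,11,15-tetramethylhexadeca-2,4,6,8,10,12,14-heptaenedial] (3 equiv)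
Product: 21 apo-8'-lycopenal [(2E,4E,6E,8E,10E,12E,14E,16E,18E)-2,6,11,15,19,23-hexamethyltetracosa-2,4,6,8,10,12,14,16,18,22-decaenal], via geranylidene ylide 20 (not isolated)
Conditions: NaOMe, CH2Cl2/MeOH, 0 °C → rt; then heptane, 80 °C
Reagents that add atoms: none
Why: Wittig reaction of the allylic ylide with one formyl group of the symmetrical dialdehyde, used in excess so that mono-olefination prevails and the surplus is recovered, forms C7'=C8'; the sterically hindered Z isomer of this bond should isomerise to E on heating.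

Step 15
Reactants: 16 5-[({(1R,2R,5R)-2-methyl-2-[(trimethylsilyl)oxy]-5-{2-[(trimethylsilyl)oxy]propan-2-yl}cyclopentyl}methyl)sulfonyl]-1-phenyl-1H-tetrazole; 21 apo-8'-lycopenal
Product: 23 bis(trimethylsilyl) ether of (all-E,2R,5R,6R)-2,6-cyclolycopene-1,5-diol, via potassium sulfonyl carbanion 22 (not isolated)
Conditions: KHMDS (KN(SiMe3)2), THF, −78 °C; 21, −78 °C → rt; then I2 (cat.), CH2Cl2, rt, daylight
Reagents that add atoms: none
Why: Julia–Kocienski olefination: the α-sulfonyl carbanion adds to the aldehyde, the alkoxide migrates to the tetrazole by Smiles rearrangement, and loss of sulfur dioxide and tetrazololate forms C7=C8, mainly E; iodine-catalysed equilibration should convert residual Z isomer, which suffers allylic strain between the ring and the C9 methyl, and the silyl ethers and the C6 centre are not affected.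

Step 16
Reactants: 23 bis(trimethylsilyl) ether of (all-E,2R,5R,6R)-2,6-cyclolycopene-1,5-diol
Product: 24 (all-E,2R,5R,6R)-2,6-cyclolycopene-1,5-diol (CNP0169920.2)
Conditions: PPTS (cat.), MeOH/CH2Cl2, 0 °C → rt
Reagents that add atoms: none
Why: Acid-catalysed methanolysis should cleave the two tertiary trimethylsilyl ethers under conditions too mild to ionise the non-allylic carbinols or to attack the polyene.

**Compound list**

1 | (S)-lactic acid [(2S)-2-hydroxypropanoic acid] | C[C@H](O)C(=O)O | starting material
2 | (2S,5S)-2-tert-butyl-5-methyl-1,3-dioxolan-4-one (tert-butyl and methyl cis) | C[C@@H]1O[C@H](C(C)(C)C)OC1=O | intermediate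
3 | lithium (2S)-2-tert-butyl-5-methyl-1,3-dioxol-4-olate (enolate of 2; formed in the flask) | CC1=C([O-])O[C@@H](C(C)(C)C)O1.[Li+] | intermediate
4 | (2S,5R)-2-tert-butyl-5-methyl-5-(prop-2-en-1-yl)-1,3-dioxolan-4-one (allyl trans to tert-butyl) | C[C@]1(CC=C)O[C@H](C(C)(C)C)OC1=O | intermediate
5 | methyl (2E)-4-[(2S,4R)-2-tert-butyl-4-methyl-5-oxo-1,3-dioxolan-4-yl]but-2-enoate | C[C@]1(C/C=C/C(=O)OC)O[C@H](C(C)(C)C)OC1=O | intermediate
6 | methyl 4-[(2S,4R)-2-tert-butyl-4-methyl-5-oxo-1,3-dioxolan-4-yl]butanoate | C[C@]1(CCCC(=O)OC)O[C@H](C(C)(C)C)OC1=O | intermediate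
7 | methyl (3R)-3-hydroxy-3-methyl-2-oxocyclopentane-1-carboxylate (C1 unassigned, enolisable) | COC(=O)C1CC[C@@](C)(O)C1=O | intermediate
8 | sodium (5R)-5-hydroxy-2-(methoxycarbonyl)-5-methylcyclopent-1-en-1-olate (enolate of 7; formed in the flask) | COC(=O)C1=C([O-])[C@](C)(O)CC1.[Na+] | intermediate
9 | methyl (3R)-3-hydroxy-3-methyl-2-{[(trifluoromethyl)sulfonyl]oxy}cyclopent-1-ene-1-carboxylate | COC(=O)C1=C(OS(=O)(=O)C(F)(F)F)[C@](C)(O)CC1 | intermediate
10 | methyl (3R)-3-hydroxy-2-(hydroxymethyl)-3-methylcyclopent-1-ene-1-carboxylate (formed in the flask) | COC(=O)C1=C(CO)[C@](C)(O)CC1 | intermediate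
11 | (4R)-4-hydroxy-4-methyl-3,4,5,6-tetrahydro-1H-cyclopenta[c]furan-1-one (precursor of the key step) | O=C1OCC2=C1CC[C@@]2(C)O | intermediate
12 | (3aS,4R,6aR)-4-hydroxy-4-methylhexahydro-1H-cyclopenta[c]furan-1-one (cis-fused, ring-fusion hydrogens cis to OH) | O=C1OC[C@@H]2[C@H]1CC[C@@]2(C)O | intermediate
13 | (1R,2S,3R)-2-(hydroxymethyl)-3-(2-hydroxypropan-2-yl)-1-methylcyclopentan-1-ol (CH2OH, carbinol side chain and ring methyl all cis) | OC[C@@H]1[C@H](C(C)(C)O)CC[C@@]1(C)O | intermediate
14 | (1R,2R,3R)-3-(2-hydroxypropan-2-yl)-1-methyl-2-{[(1-phenyl-1H-tetrazol-5-yl)sulfanyl]methyl}cyclopentan-1-ol | c1ccccc1-n1nnnc1SC[C@@H]1[C@H](C(C)(C)O)CC[C@@]1(C)O | intermediate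
15 | (1R,2R,3R)-3-(2-hydroxypropan-2-yl)-1-methyl-2-{[(1-phenyl-1H-tetrazol-5-yl)sulfonyl]methyl}cyclopentan-1-ol | c1ccccc1-n1nnnc1S(=O)(=O)C[C@@H]1[C@H](C(C)(C)O)CC[C@@]1(C)O | intermediate
16 | 5-[({(1R,2R,5R)-2-methyl-2-[(trimethylsilyl)oxy]-5-{2-[(trimethylsilyl)oxy]propan-2-yl}cyclopentyl}methyl)sulfonyl]-1-phenyl-1H-tetrazole | c1ccccc1-n1nnnc1S(=O)(=O)C[C@@H]1[C@H](C(C)(C)O[Si](C)(C)C)CC[C@@]1(C)O[Si](C)(C)C | intermediate
17 | geranyl bromide [(2E)-1-bromo-3,7-dimethylocta-2,6-diene] | CC(C)=CCC/C(C)=C/CBr | starting material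
18 | [(2E)-3,7-dimethylocta-2,6-dien-1-yl]triphenylphosphonium bromide | CC(C)=CCC/C(C)=C/C[P+](c1ccccc1)(c1ccccc1)c1ccccc1.[Br-] | intermediate
19 | crocetindialdehyde [(2E,4E,6E,8E,10E,12E,14E)-2,6,11,15-tetramethylhexadeca-2,4,6,8,10,12,14-heptaenedial] | O=C/C(C)=C/C=C/C(C)=C/C=C/C=C(C)/C=C/C=C(C)/C=O | starting material
20 | [(2E)-3,7-dimethylocta-2,6-dien-1-ylidene]triphenylphosphorane (formed in the flask) | CC(C)=CCC/C(C)=C/C=P(c1ccccc1)(c1ccccc1)c1ccccc1 | intermediate
21 | apo-8'-lycopenal [(2E,4E,6E,8E,10E,12E,14E,16E,18E)-2,6,11,15,19,23-hexamethyltetracosa-2,4,6,8,10,12,14,16,18,22-decaenal] | CC(C)=CCC/C(C)=C/C=C/C(C)=C/C=C/C(C)=C/C=C/C=C(C)/C=C/C=C(C)/C=O | intermediate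
22 | potassium salt of the α-sulfonyl carbanion of 16 (formed in the flask) | c1ccccc1-n1nnnc1S(=O)(=O)[CH-][C@@H]1[C@H](C(C)(C)O[Si](C)(C)C)CC[C@@]1(C)O[Si](C)(C)C.[K+] | intermediate
23 | bis(trimethylsilyl) ether of (all-E,2R,5R,6R)-2,6-cyclolycopene-1,5-diol | CC(C)=CCC/C(C)=C/C=C/C(C)=C/C=C/C(C)=C/C=C/C=C(C)/C=C/C=C(C)/C=C/[C@@H]1[C@H](C(C)(C)O[Si](C)(C)C)CC[C@@]1(C)O[Si](C)(C)C | intermediate
24 | (all-E,2R,5R,6R)-2,6-cyclolycopene-1,5-diol, CNP0169920.2 (cyclopentane end group: C5 methyl, C7 chain and C1 carbinol cis; C5 hydroxyl cis to H-6 and H-2) | CC(C)=CCC/C(C)=C/C=C/C(C)=C/C=C/C(C)=C/C=C/C=C(C)/C=C/C=C(C)/C=C/[C@@H]1[C@H](C(C)(C)O)CC[C@@]1(C)O | target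

**Step count and risks**

Total step count: 16. Longest linear sequence: 14 steps (steps 1 to 12, then 15 and 16); steps 13 and 14 form the C30 aldehyde in a two-step branch.

The three steps most likely to fail:

First, step 8, the key hydrogenation. The electron-poor, tetrasubstituted alkene may turn over slowly, and the catalyst may be lost to inactive hydride-bridged iridium clusters before conversion is complete. The fallback keeps the hydroxyl-directed hydrogenation but moves it to a non-conjugated alkene; it sets out from 11 and comes back at 12. Reduction of 11 with DIBAL-H (iBu2AlH) in CH2Cl2 at −78 °C → 0 °C should give the ene-triol (1R)-2,3-bis(hydroxymethyl)-1-methylcyclopent-2-en-1-ol F1. Hydrogenation of F1 with [Ir(cod)(PCy3)(py)]PF6 under H2 in CH2Cl2 should then give the all-cis triol (1R,2S,3R)-2,3-bis(hydroxymethyl)-1-methylcyclopentan-1-ol F2; the two primary hydroxyls lie in the alkene plane, so the C5 hydroxyl remains the only face-defining ligand. Ag2CO3 on Celite in refluxing toluene should oxidise the less hindered C1 carbinol, remote from the quaternary C5, and the lactol that forms is oxidised on to lactone 12.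

Second, step 5, the ring closure on the dioxolanone. The ester enolate may be consumed by intermolecular acylation, or the acetal may be opened by the amide base, before the five-membered ring can close. The fallback separates acetal cleavage from ring closure; it sets out from 6 and comes back at 7. NaOMe in MeOH at 0 °C should open the dioxolanone to dimethyl (2R)-2-hydroxy-2-methylhexanedioate F3. TESOTf and 2,6-lutidine in CH2Cl2 should protect the tertiary alcohol as dimethyl (2R)-2-methyl-2-[(triethylsilyl)oxy]hexanedioate F4. A classical Dieckmann condensation (KOtBu, THF, 0 °C → rt), for which only one ester has α-hydrogens and so only one regiochemistry is possible, should give methyl (3R)-3-methyl-2-oxo-3-[(triethylsilyl)oxy]cyclopentane-1-carboxylate F5. HF·pyridine in THF then removes the silyl group to give 7.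

Third, step 15, the Julia–Kocienski coupling. Conversion may be low and material may be lost through base-induced degradation and E/Z scrambling when the sparingly soluble C30 polyenal meets the hindered potassium carbanion. The fallback changes the order of the fragment couplings; it sets out from 16 and comes back at 23. Carbanion 22, made from 16 as in step 15, is added to an excess of the shorter, more soluble and more electrophilic dialdehyde 19 (THF, −78 °C → rt, then iodine equilibration). This should give the ring-bearing C30 aldehyde (2E,4E,6E,8E,10E,12E,14E,16E)-2,6,11,15-tetramethyl-17-{(1R,2R,5R)-2-methyl-2-[(trimethylsilyl)oxy]-5-{2-[(trimethylsilyl)oxy]propan-2-yl}cyclopentyl}heptadeca-2,4,6,8,10,12,14,16-octaenal F6. The geranyl end is then attached by Wittig reaction of F6 with ylide 20 (from 18, NaOMe, CH2Cl2/MeOH), followed by heating in heptane, to give 23.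

Further compounds

F1 | step 8 | (1R)-2,3-bis(hydroxymethyl)-1-methylcyclopent-2-en-1-ol | OCC1=C(CO)CC[C@@]1(C)O
F2 | step 8 | (1R,2S,3R)-2,3-bis(hydroxymethyl)-1-methylcyclopentan-1-ol | OC[C@@H]1[C@H](CO)CC[C@@]1(C)O
F3 | step 5 | dimethyl (2R)-2-hydroxy-2-methylhexanedioate | COC(=O)[C@](C)(O)CCCC(=O)OC
F4 | step 5 | dimethyl (2R)-2-methyl-2-[(triethylsilyl)oxy]hexanedioate | COC(=O)[C@](C)(O[Si](CC)(CC)CC)CCCC(=O)OC
F5 | step 5 | methyl (3R)-3-methyl-2-oxo-3-[(triethylsilyl)oxy]cyclopentane-1-carboxylate | COC(=O)C1CC[C@@](C)(O[Si](CC)(CC)CC)C1=O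
F6 | step 15 | (2E,4E,6E,8E,10E,12E,14E,16E)-2,6,11,15-tetramethyl-17-{(1R,2R,5R)-2-methyl-2-[(trimethylsilyl)oxy]-5-{2-[(trimethylsilyl)oxy]propan-2-yl}cyclopentyl}heptadeca-2,4,6,8,10,12,14,16-octaenal | O=C/C(C)=C/C=C/C(C)=C/C=C/C=C(C)/C=C/C=C(C)/C=C/[C@@H]1[C@H](C(C)(C)O[Si](C)(C)C)CC[C@@]1(C)O[Si](C)(C)C
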